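**Assumption:** the SMILES as written is taken as the definition of the target. It places H‑9 anti to the C8–C15 bond (δ‑lactone trans‑fused to the cyclohexanol ring, 11‑OH equatorial), and the route is aimed at exactly that configuration.

**Atom labels used below (ent‑kaurane numbering):** A ring = C1–C5 + C10; C6 = CHO carbon; C7 = lactone C=O; C8 = quaternary bridgehead; C9 = CH; C11 = CHOH; C13 = bridgehead CH; C15 = ketone; C16=C17 = methylene; C18 = CH3 and C19 = CH2OAc on C4; C20 = lactone OCH2.

## Retrosynthetic overview

1. Target ⇐ acetal hydrolysis, allylic oxidation and C11 reduction of tetracycle 14; D ring (C13–C16) by 5‑exo vinyl‑radical cyclization of a propargylic alcohol.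
2. C8 quaternary centre ⇐ Birch reductive carboxylation of the aromatic spiro‑isochromanone 9, then lactone transposition: the old aryl lactone C=O becomes C15 and the new CO2Me becomes the C7 lactone.
3. A ring (C10, C5, C4) ⇐ enantioselective desymmetrization of the achiral spiro‑cyclohexadienone 4, two C4 enolate alkylations, then excision of C3=O.
4. Spirodienone 4 ⇐ dearomative para‑alkylation of biaryl phenol 3 with a CH2 linchpin; 3 ⇐ 3‑methoxybenzoic acid + 4‑bromophenol.
5. Ring order: biaryl → lactone/A ring (spiro) → A ring elaborated → C ring dearomatized → D ring.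

## Route

**Step 1**
Reactants: 1, 3‑methoxybenzoic acid; 2, 4‑bromophenol
Product: 3, 2‑(4‑hydroxyphenyl)‑3‑methoxybenzoic acid
Conditions: LiTMP (2.2 equiv), THF, −78 → 0 °C; B(OiPr)3; then 2, Pd(OAc)2/SPhos, K3PO4 (aq), 65 °C (one pot)
Reagents that add atoms: none
Why: carboxylate/OMe‑cooperative directed ortho‑metalation at C2, borylation, then Suzuki–Miyaura coupling; no stereocentre.

**Step 2**
Reactants: 3, biaryl acid
Product: 4, 5‑methoxyspiro[isochromane‑4,1′‑cyclohexa‑2′,5′‑diene]‑1,4′‑dione (achiral; lactone C=O = future C15, OCH2 = C20, spiro C = C10)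
Conditions: Cs2CO3 (1 equiv), ClCH2I, DMF, 0 °C; strip volatiles; then Cs2CO3 (1.5 equiv), NaI (cat.), MeCN, 0.01 M, 60 °C
Reagents that add atoms: chloroiodomethane, ClCI
Why: carboxylate O‑alkylation gives the chloromethyl ester; the phenoxide can only reach it through its para carbon (6‑exo‑tet Winstein–Baird Ar1‑6 alkylative dearomatization), giving a symmetric spirodienone.

**Step 3**
Reactants: 4, spirodienone
Product: 5, C5‑(1,3‑dioxolan‑2‑yl) spiro‑enone (C1=C2–C3=O retained; dioxolane on C5 cis to C20, trans to the aryl carbon)
Conditions: 1,3‑dioxolane (excess), TBADT (2 mol %), carbazole‑tethered chiral primary amine·TFA (20 mol %, enantiomer giving the C5 configuration shown), MeCN, 390 nm, 10 °C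
Reagents that add atoms: 1,3‑dioxolane, C1COCO1
Why: Proposed new method: decatungstate HAT generates the nucleophilic dioxolan‑2‑yl radical (a formyl‑radical equivalent), which is trapped by the chiral iminium ion of one enantiotopic enone arm, anti to the edge‑on aryl group; this desymmetrizing step sets C5 and C10. Closest known reactions: decatungstate/dioxolane Giese addition to enones, and enantioselective iminium‑ion trapping of acetal‑type radicals with chiral primary amines.

**Step 4**
Reactants: 5
Product: 6, C4‑(benzyloxymethyl) derivative of 5 (mainly trans to the dioxolane; C4 configuration is erased in step 5)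
Conditions: LDA, THF, −78 °C; BnOCH2Cl, −78 → −20 °C
Reagents that add atoms: benzyl chloromethyl ether, ClCOCc1ccccc1
Why: C4 is the only enolizable position (C2 is vinylic, C10 quaternary); C‑alkylation of the cross‑conjugated lithium dienolate.

**Step 5**
Reactants: 6
Product: 7, C4‑methyl‑C4‑(benzyloxymethyl) spiro‑enone (CH2OBn cis to dioxolane and C20; CH3 on the aryl face)
Conditions: KHMDS, THF, −78 °C; MeI, −78 → 0 °C
Reagents that add atoms: iodomethane, CI
Why: enolate alkylation; MeI enters equatorially, anti to the syn‑axial C20H2–O on C10 and anti to the adjacent dioxolane (podocarpate‑type C4 alkylation), setting the C4 quaternary centre.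

**Step 6**
Reactants: 7
Product: 8, enol triflate (C1H2–C2H=C3–OTf)
Conditions: L‑Selectride, THF, −78 °C; then PhNTf2, −78 °C → rt
Reagents that add atoms: N‑phenyl‑bis(trifluoromethanesulfonimide), O=S(=O)(N(c1ccccc1)S(=O)(=O)C(F)(F)F)C(F)(F)F
Why: conjugate hydride reduction (1,2‑attack blocked by quaternary C4) gives a regiodefined enolate, trapped as the enol triflate.

**Step 7**
Reactants: 8
Product: 9, aromatic spiro‑isochromanone with saturated A ring (C5 dioxolane, C4 CH3/CH2OBn)
Conditions: H2 (1 atm), PtO2, EtOAc, rt
Reagents that add atoms: none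
Why: hydrogenation/hydrogenolysis of the enol triflate to CH2–CH2 removes the C3 oxygen; arene, lactone, acetal and benzyl ether survive Pt.

**Step 8**
Reactants: 9
Product: 10, dearomatized lactone ester (C8 quaternary: lactone C=O and CO2Me; ring C 1,4‑diene with C9=C11(OMe) and C13=C14; C19–OH free; CO2Me cis to C1, anti to C5 on the lactone ring)
Conditions: Li (5 equiv), NH3/THF, t‑BuOH (1 equiv), −78 °C; isoprene; remove NH3; CO2 (g), −78 °C; pH 5 buffer; TMSCHN2, PhMe/MeOH, 0 °C
Reagents that add atoms: carbon dioxide, O=C=O; trimethylsilyldiazomethane, C[Si](C)(C)C=[N+]=[N-]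
Why: Birch reduction of the aroyl lactone (protonation para at C12; meta‑OMe kept as enol ether) gives the lactone dienolate, which is carboxylated at C8. C5 is held pseudo‑axial by A1,3 strain with the C11–OMe, so CO2 adds from the opposite (C1) face and sets C8 by 1,3‑induction. The benzyl ether is cleaved in the same pot; the acid is then esterified.

**Step 9**
Reactants: 10
Product: 11, conjugated diene isomer (C9=C11(OMe)–C12=C13, C14H2)
Conditions: RhCl(PPh3)3 (5 mol %), PhMe, 80 °C
Reagents that add atoms: none
Why: Rh–H isomerization of the disubstituted alkene into conjugation (Birch–Subba Rao 1,4‑ to 1,3‑diene isomerization); the tetrasubstituted enol ether and C8 are untouched.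

**Step 10**
Reactants: 11
Product: 12, transposed δ‑lactone (C7(=O)–O–C20) bearing C8–CH(OH)–C≡CH (C15 epimers); C15 cis to C5
Conditions: DIBAL‑H (2.2 equiv), CH2Cl2, −78 °C; then HC≡CMgBr (5 equiv), THF, −78 → 0 °C; NH4Cl (aq)
Reagents that add atoms: ethynylmagnesium bromide, C#C[Mg]Br
Why: the lactone is reduced to the lactol in preference to the hindered methyl ester; the ring‑opened aldehyde is intercepted by the Grignard reagent while the freed C20 alkoxide closes onto the C7 ester (6‑exo‑trig translactonization). C8 is not touched, so the old lactone carbon (now C15) ends up cis to C5.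

**Step 11**
Reactants: 12
Product: 13, C19 acetate of 12
Conditions: Ac2O (1.2 equiv), pyridine, CH2Cl2, 0 °C
Reagents that add atoms: acetic anhydride, CC(=O)OC(C)=O
Why: selective acylation of the primary alcohol over the neopentyl secondary propargylic alcohol.

**Step 12**
Reactants: 13
Product: 14, bicyclo[3.2.1]octane ketone (C16=C17H2, C15–OH, C11=O, H‑9 anti to the C15–C16 bridge)
Conditions: Bu3SnH (slow addition), AIBN, PhH, 80 °C; then TsOH·H2O (cat.), wet CH2Cl2, rt
Reagents that add atoms: water, O
Why: Stork‑type stannyl‑radical addition to the alkyne and 5‑exo vinyl‑radical cyclization onto the diene terminus C13 (the tether forces C13 cis to C15). H‑atom transfer or enol‑ether protonation at C9 occurs on the exo face opposite the new bridge. Acid then effects protodestannylation and enol‑ether hydrolysis.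

**Step 13**
Reactants: 14
Product: 15, 11‑equatorial alcohol
Conditions: SmI2, HMPA, THF/i‑PrOH, 0 °C
Reagents that add atoms: none
Why: single‑electron ketone reduction gives the thermodynamically preferred equatorial alcohol (compare Na/ROH on tropinone giving pseudotropine); hydride reagents would attack the exo face and give the wrong axial epimer.

**Step 14**
Reactants: 15
Product: 16, exo‑methylene enone (C15=O) with C6 still as the dioxolane
Conditions: MnO2 (excess), CH2Cl2, rt
Reagents that add atoms: none
Why: chemoselective oxidation of the allylic alcohol; the saturated C11–OH is untouched.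

**Step 15**
Reactants: 16
Product: 17, target
Conditions: 1 M HCl, THF, 0 °C → rt
Reagents that add atoms: water, O
Why: acetal hydrolysis releases the C6 aldehyde; acetate, β‑keto lactone and enone tolerate brief dilute acid.

## Compound list

1 | 3‑methoxybenzoic acid | COc1cccc(C(=O)O)c1 | starting material
2 | 4‑bromophenol | Oc1ccc(Br)cc1 | starting material
3 | 2‑(4‑hydroxyphenyl)‑3‑methoxybenzoic acid | COc1cccc(C(=O)O)c1-c1ccc(O)cc1 | intermediate
4 | 5‑methoxyspiro[isochromane‑4,1′‑cyclohexa‑2′,5′‑diene]‑1,4′‑dione | COc1cccc2C(=O)OCC3(C=CC(=O)C=C3)c12 | intermediate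
5 | C5‑dioxolanyl spiro‑enone (dioxolane cis to C20) | COc1cccc2C(=O)OC[C@]3(C=CC(=O)C[C@H]3C5OCCO5)c12 | intermediate
6 | C4‑(benzyloxymethyl) spiro‑enone | COc1cccc2C(=O)OC[C@]3(C=CC(=O)[C@H](COCc4ccccc4)[C@H]3C5OCCO5)c12 | intermediate
7 | C4‑methyl‑C4‑(benzyloxymethyl) spiro‑enone | COc1cccc2C(=O)OC[C@]3(C=CC(=O)[C@@](C)(COCc4ccccc4)[C@H]3C5OCCO5)c12 | intermediate
8 | C3 enol triflate | COc1cccc2C(=O)OC[C@]3(CC=C(OS(=O)(=O)C(F)(F)F)[C@@](C)(COCc4ccccc4)[C@H]3C5OCCO5)c12 | intermediate
9 | aromatic spiro‑isochromanone, saturated A ring | COc1cccc2C(=O)OC[C@]3(CCC[C@@](C)(COCc4ccccc4)[C@H]3C5OCCO5)c12 | intermediate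
10 | Birch carboxylation product (1,4‑diene, lactone + CO2Me on C8) | COC(=O)[C@@]12C=CCC(OC)=C1[C@@]1(CCC[C@@](C)(CO)[C@H]1C5OCCO5)COC2=O | intermediate
11 | conjugated methoxydiene isomer | COC(=O)[C@@]12CC=CC(OC)=C1[C@@]1(CCC[C@@](C)(CO)[C@H]1C5OCCO5)COC2=O | intermediate
12 | transposed lactone, propargylic alcohol (C15 epimers) | C#CC(O)[C@]12CC=CC(OC)=C1[C@@]1(CCC[C@@](C)(CO)[C@H]1C5OCCO5)COC2=O | intermediate
13 | C19 acetate | C#CC(O)[C@]12CC=CC(OC)=C1[C@@]1(CCC[C@@](C)(COC(C)=O)[C@H]1C5OCCO5)COC2=O | intermediate
14 | bicyclo[3.2.1] C11 ketone, C15 alcohol | C=C1C(O)[C@]23C[C@H]1CC(=O)[C@@H]2[C@@]1(CCC[C@@](C)(COC(C)=O)[C@H]1C5OCCO5)COC3=O | intermediate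
15 | C11 equatorial alcohol, C15 alcohol | C=C1C(O)[C@]23C[C@H]1C[C@@H](O)[C@@H]2[C@@]1(CCC[C@@](C)(COC(C)=O)[C@H]1C5OCCO5)COC3=O | intermediate
16 | enone, C6 dioxolane | C=C1C(=O)[C@]23C[C@H]1C[C@@H](O)[C@@H]2[C@@]1(CCC[C@@](C)(COC(C)=O)[C@H]1C5OCCO5)COC3=O | intermediate
17 | target | C=C1C(=O)[C@]23C[C@H]1C[C@@H](O)[C@@H]2[C@@]1(CCC[C@@](C)(COC(C)=O)[C@H]1C=O)COC3=O | target

## Summary

Total steps: 15. Longest linear sequence: 15 (fully linear from 3‑methoxybenzoic acid).

Three steps most likely to fail, each with a fallback that changes the approach: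

1. **Step 3 (radical/iminium desymmetrization).** Enantio‑ and face‑selectivity on a hindered cross‑conjugated dienone are unproven. Fallback: switch to a polar desymmetrization — a cinchona primary‑amine‑catalysed nitro‑Michael addition of nitromethane to 4, followed by a Nef reaction run under acetalizing conditions to reach 5 (one extra step).
2. **Step 8 (Birch carboxylation: facial selectivity at C8).** If CO2 enters on the C5 face instead, use the stereocomplementary direct tactic: Birch reductive alkylation of 9 with propargyl bromide, so that the electrophile itself becomes C15 and the original lactone stays as C7. Then carry out the radical cyclization and install C15=O at the end by SeO2 allylic oxidation and Dess–Martin oxidation. One of the two tactics must give the required C8 configuration.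
3. **Step 12 (C9 configuration after cyclization).** If protonation gives the cis‑fused lactone instead, set C9 earlier: hydrolyse the enol ether at the stage of 10, before transposition, where the required C9 configuration corresponds to the cis‑fused old lactone. Then carry the enone through Luche reduction and silyl protection, lactone transposition, and radical cyclization onto the allylic‑ether alkene.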